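**Strategy.** Ring A is a para-dioxygenated benzene (O1 on C8a, OH on C6, OMe on C7 and C8), that is, twofold-symmetric 2,3-dimethoxyhydroquinone, the reduced form of quinone ring B. The pyran ring is therefore disconnected at O1–C2 and C4–C4a. A formal [3+3] annulation joins the hydroquinone (one O–H and its only free ortho C–H) to a 2-arylacrolein carrying ring B as its tetramethoxy ether. It runs through ortho-hydroxyalkylation, a vinyl ortho-quinone methide and oxa-6π electrocyclisation, and gives the isoflav-3-ene in one operation. Iridium-catalysed asymmetric hydrogenation then sets C3 (S), and oxidative demethylation unveils the quinone. Both rings come from 1,2,3,4-tetramethoxybenzene.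

Key step: step 3

Remark: C3 of the target is (S) (CIP order C2 > quinonyl carbon > C4 > H); chroman numbering O1, C2, C3, C4, C4a, C5–C8, C8a is used, ring B positions are primed.

Step 1
Reactants: 1 1,2,3,4-tetramethoxybenzene
Product: 3 2,3-dimethoxybenzene-1,4-diol, via 2,3-dimethoxy-1,4-benzoquinone 2 (not isolated)
Conditions: (NH4)2Ce(NO3)6 (2.5 equiv), MeCN/H2O, 0 °C; then Na2S2O4 (aq.), EtOAc, rt, Ar
Reagents that add atoms: water, O
Why: Oxidative demethylation of the para-dimethoxy pair (arene radical cation, water adds at the ipso carbons, methanol leaves) should give the symmetric quinone, which dithionite reduces in the same work-up to the air-sensitive hydroquinone.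

Step 2
Reactants: 1 1,2,3,4-tetramethoxybenzene; 4 2-bromo-3,3-diethoxyprop-1-ene
Product: 7 1-(3,3-diethoxyprop-1-en-2-yl)-2,3,4,5-tetramethoxybenzene, via aryllithium 5 (not isolated), via arylzinc chloride 6 (not isolated)
Conditions: n-BuLi, TMEDA, THF, 0 °C; ZnCl2, 0 °C to rt; then 4, Pd2(dba)3 (2 mol%), SPhos (8 mol%), THF, 50 °C
Reagents that add atoms: none
Why: Directed ortho-lithiation at the only kind of ring C–H (each is ortho to OMe), transmetalation to zinc and Negishi coupling with the vinyl bromide should give the acetal-masked 2-arylacrolein.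

Step 3
Reactants: 3 2,3-dimethoxybenzene-1,4-diol; 7 1-(3,3-diethoxyprop-1-en-2-yl)-2,3,4,5-tetramethoxybenzene
Product: 11 7,8-dimethoxy-3-(2,3,4,5-tetramethoxyphenyl)-2H-chromen-6-ol, via enal 8 (not isolated), via benzodioxaborin 9 (not isolated), via ortho-quinone methide 10 (not isolated)
Conditions: PhB(OH)2 (1.2 equiv), AcOH (aq. 90%)/toluene, 80 °C then reflux with azeotropic removal of water, Ar; 3 in excess (3 equiv), 7 added slowly
Reagents that add atoms: none
Why: Acid unmasks enal 8; PhB(OH)2 condenses with one O–H of 3 and with the aldehyde and delivers the carbonyl carbon through a six-membered boron-bound transition state to the ortho carbon (C4–C4a bond, benzodioxaborin 9), and thermal loss of PhB(OH)2 gives the vinyl ortho-quinone methide 10, which closes to 11 (O1–C2 bond). The closest known reaction type is the arylboronic-acid-templated condensation of phenols with α,β-unsaturated aldehydes to 2H-chromenes. The pyran ring closes by a thermal oxa-6π electrocyclisation of the 1-oxatriene O1=C8a–C4a=C4–C3=C2 (pericyclic, not an ionic exo or endo attack), made irreversible by rearomatisation of ring A. No stereocentre is created: C3 stays sp2 and the transient carbinol centre of 9 is erased in 10. The step needs site selectivity, 1,2- over 1,4-addition and mono-annulation: the twofold symmetry of 3 and the single free ortho C–H beside each OH (the other ortho position carries OMe) allow only one regioisomer, the boron template enforces attack at the carbonyl carbon, and excess 3 with slow addition of 7 limits a second annulation and enal self-condensation.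

Step 4
Reactants: 11 7,8-dimethoxy-3-(2,3,4,5-tetramethoxyphenyl)-2H-chromen-6-ol
Product: 12 7,8-dimethoxy-3-(2,3,4,5-tetramethoxyphenyl)-2H-chromen-6-yl acetate
Conditions: Ac2O, pyridine, DMAP (cat.), CH2Cl2, 0 °C to rt
Reagents that add atoms: acetic anhydride, CC(=O)OC(C)=O
Why: DMAP-catalysed O-acylation should protect the air-sensitive para-alkoxyphenol and later shield ring A from the cerium oxidant.

Step 5
Reactants: 12 7,8-dimethoxy-3-(2,3,4,5-tetramethoxyphenyl)-2H-chromen-6-yl acetate
Product: 13 (3S)-7,8-dimethoxy-3-(2,3,4,5-tetramethoxyphenyl)-3,4-dihydro-2H-chromen-6-yl acetate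
Conditions: [Ir(cod)((4R,5R)-ThrePHOX)]BArF (2 mol%), H2 (50 bar), CH2Cl2, rt
Reagents that add atoms: none
Why: Iridium-catalysed asymmetric hydrogenation of a trisubstituted 3-aryl-2H-chromene with a chiral P,N ligand should add H2 to one enantiotopic face of C3=C4 under catalyst control, creating C3; the ligand enantiomer is chosen to give (3S) (the (4R,5R) series by analogy with other 3-aryl-2H-chromenes, otherwise its mirror image).

Step 6
Reactants: 13 (3S)-7,8-dimethoxy-3-(2,3,4,5-tetramethoxyphenyl)-3,4-dihydro-2H-chromen-6-yl acetate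
Product: 14 (3S)-3-(4,5-dimethoxy-3,6-dioxocyclohexa-1,4-dien-1-yl)-7,8-dimethoxy-3,4-dihydro-2H-chromen-6-yl acetate
Conditions: (NH4)2Ce(NO3)6 (2.5 equiv), MeCN/H2O (2:1), 0 °C
Reagents that add atoms: water, O
Why: Oxidative demethylation should be ring-selective, because tetramethoxy ring B with its para-dimethoxy pair (C2' and C5') is far more easily oxidised than acetylated ring A, which has no para-dialkoxy pair; the sp3 stereocentre is not touched in the acidic medium.

Step 7
Reactants: 14 (3S)-3-(4,5-dimethoxy-3,6-dioxocyclohexa-1,4-dien-1-yl)-7,8-dimethoxy-3,4-dihydro-2H-chromen-6-yl acetate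
Product: 15 5-[(3S)-6-hydroxy-7,8-dimethoxy-3,4-dihydro-2H-chromen-3-yl]-2,3-dimethoxycyclohexa-2,5-diene-1,4-dione
Conditions: HCl (0.5 M in MeOH), 0 °C to rt, Ar
Reagents that add atoms: none
Why: Acid-catalysed transesterification should cleave the aryl acetate while avoiding base-induced quinone methide tautomerisation at C3–H (epimerisation); any methoxy exchange on the quinone is degenerate in methanol.

**Compound list**

1 | 1,2,3,4-tetramethoxybenzene | COc1ccc(OC)c(OC)c1OC | starting material
2 | 2,3-dimethoxy-1,4-benzoquinone | COC1=C(OC)C(=O)C=CC1=O | intermediate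
3 | 2,3-dimethoxybenzene-1,4-diol | COc1c(O)ccc(O)c1OC | intermediate
4 | 2-bromo-3,3-diethoxyprop-1-ene | C=C(Br)C(OCC)OCC | starting material
5 | (2,3,4,5-tetramethoxyphenyl)lithium | [Li]c1cc(OC)c(OC)c(OC)c1OC | intermediate
6 | chloro(2,3,4,5-tetramethoxyphenyl)zinc | Cl[Zn]c1cc(OC)c(OC)c(OC)c1OC | intermediate
7 | 1-(3,3-diethoxyprop-1-en-2-yl)-2,3,4,5-tetramethoxybenzene | C=C(C(OCC)OCC)c1cc(OC)c(OC)c(OC)c1OC | intermediate
8 | 2-(2,3,4,5-tetramethoxyphenyl)prop-2-enal | C=C(C=O)c1cc(OC)c(OC)c(OC)c1OC | intermediate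
9 | 7,8-dimethoxy-2-phenyl-4-[1-(2,3,4,5-tetramethoxyphenyl)ethenyl]-4H-1,3,2-benzodioxaborinin-6-ol (racemic at C4) | C=C(c1cc(OC)c(OC)c(OC)c1OC)C1OB(c2ccccc2)Oc2c(OC)c(OC)c(O)cc21 | intermediate
10 | (6Z)-4-hydroxy-2,3-dimethoxy-6-[2-(2,3,4,5-tetramethoxyphenyl)prop-2-en-1-ylidene]cyclohexa-2,4-dien-1-one | C=C(c1cc(OC)c(OC)c(OC)c1OC)/C=C1/C=C(O)C(OC)=C(OC)C1=O | intermediate
11 | 7,8-dimethoxy-3-(2,3,4,5-tetramethoxyphenyl)-2H-chromen-6-ol | COc1cc(C2=Cc3cc(O)c(OC)c(OC)c3OC2)c(OC)c(OC)c1OC | intermediate
12 | 7,8-dimethoxy-3-(2,3,4,5-tetramethoxyphenyl)-2H-chromen-6-yl acetate | COc1cc(C2=Cc3cc(OC(C)=O)c(OC)c(OC)c3OC2)c(OC)c(OC)c1OC | intermediate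
13 | (3S)-7,8-dimethoxy-3-(2,3,4,5-tetramethoxyphenyl)-3,4-dihydro-2H-chromen-6-yl acetate | COc1cc([C@H]2COc3c(cc(OC(C)=O)c(OC)c3OC)C2)c(OC)c(OC)c1OC | intermediate
14 | (3S)-3-(4,5-dimethoxy-3,6-dioxocyclohexa-1,4-dien-1-yl)-7,8-dimethoxy-3,4-dihydro-2H-chromen-6-yl acetate | COC1=C(OC)C(=O)C([C@H]2COc3c(cc(OC(C)=O)c(OC)c3OC)C2)=CC1=O | intermediate
15 | 5-[(3S)-6-hydroxy-7,8-dimethoxy-3,4-dihydro-2H-chromen-3-yl]-2,3-dimethoxycyclohexa-2,5-diene-1,4-dione | COC1=C(OC)C(=O)C([C@H]2COc3c(cc(O)c(OC)c3OC)C2)=CC1=O | target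

**Step count.** Total: 7 steps. Longest linear sequence: 6 steps (steps 2 to 7 from 1, or step 1 followed by steps 3 to 7).

**Steps most likely to fail**

Step 3 (key annulation). The unmasked enal may be consumed by hetero-Diels–Alder dimerisation or polymerisation, the hydroquinone may add in the conjugate (1,4) sense instead of at the carbonyl carbon, or a second annulation may occur at the remaining OH. The fallback makes the two bonds in separate operations from the quinone oxidation level; it sets out from 1 and comes back at 11. Arylzinc 6 (made from 1 as in step 2) is coupled under the same Negishi conditions with (2-bromoallyl)trimethylsilane (C=C(Br)C[Si](C)(C)C) to give trimethyl[2-(2,3,4,5-tetramethoxyphenyl)prop-2-en-1-yl]silane F1. Quinone 2, here isolated after the cerium oxidation of step 1 and before the dithionite treatment, undergoes Hosomi–Sakurai conjugate allylation with F1 (BF3·OEt2, CH2Cl2, −78 °C). This forms the C4–C4a bond and should give 2,3-dimethoxy-5-[2-(2,3,4,5-tetramethoxyphenyl)prop-2-en-1-yl]benzene-1,4-diol F2. Oxidation with Ag2O should give 2,3-dimethoxy-5-[2-(2,3,4,5-tetramethoxyphenyl)prop-2-en-1-yl]cyclohexa-2,5-diene-1,4-dione F3. Heating F3 in pyridine should tautomerise it to the same ortho-quinone methide 10, which electrocyclises (O1–C2 bond) to 11.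

Step 5 (asymmetric hydrogenation). The ortho-methoxy, tetraoxygenated 3-aryl group may slow turnover or lower facial selectivity. The fallback replaces catalytic induction by resolution; it sets out from 12 and comes back at 13. Hydrogenation without a chiral catalyst (H2, Pd/C, EtOAc) should give racemic 7,8-dimethoxy-3-(2,3,4,5-tetramethoxyphenyl)-3,4-dihydro-2H-chromen-6-yl acetate F4. The enantiomers are then separated by preparative chromatography on a chiral stationary phase (supercritical CO2/MeOH, amylose carbamate phase), and the (3S) enantiomer is taken on as 13.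

Step 7 (acetate removal beside the quinone). The quinone may be lost by conjugate addition of methanol, or the ee may erode through quinone methide tautomerisation at C3–H during ester cleavage. The fallback masks the quinone by reduction; it sets out from 14 and comes back at 15. Aqueous Na2S2O4 (EtOAc, rt) should reduce 14 to (3S)-3-(2,5-dihydroxy-3,4-dimethoxyphenyl)-7,8-dimethoxy-3,4-dihydro-2H-chromen-6-yl acetate F5, which is stable to base. K2CO3 in degassed MeOH then cleaves the acetate to (3S)-3-(2,5-dihydroxy-3,4-dimethoxyphenyl)-7,8-dimethoxy-3,4-dihydro-2H-chromen-6-ol F6. Stirring under air (or with one equivalent of Ag2O) should reoxidise only the ring B hydroquinone, since the para-alkoxyphenol of ring A is harder to oxidise, and return 15.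

Further compounds
F1 | step 3 | trimethyl[2-(2,3,4,5-tetramethoxyphenyl)prop-2-en-1-yl]silane | C=C(C[Si](C)(C)C)c1cc(OC)c(OC)c(OC)c1OC
F2 | step 3 | 2,3-dimethoxy-5-[2-(2,3,4,5-tetramethoxyphenyl)prop-2-en-1-yl]benzene-1,4-diol | C=C(Cc1cc(O)c(OC)c(OC)c1O)c1cc(OC)c(OC)c(OC)c1OC
F3 | step 3 | 2,3-dimethoxy-5-[2-(2,3,4,5-tetramethoxyphenyl)prop-2-en-1-yl]cyclohexa-2,5-diene-1,4-dione | C=C(CC1=CC(=O)C(OC)=C(OC)C1=O)c1cc(OC)c(OC)c(OC)c1OC
F4 | step 5 | racemic 7,8-dimethoxy-3-(2,3,4,5-tetramethoxyphenyl)-3,4-dihydro-2H-chromen-6-yl acetate | COc1cc(C2COc3c(cc(OC(C)=O)c(OC)c3OC)C2)c(OC)c(OC)c1OC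
F5 | step 7 | (3S)-3-(2,5-dihydroxy-3,4-dimethoxyphenyl)-7,8-dimethoxy-3,4-dihydro-2H-chromen-6-yl acetate | COc1c(O)cc([C@H]2COc3c(cc(OC(C)=O)c(OC)c3OC)C2)c(O)c1OC
F6 | step 7 | (3S)-3-(2,5-dihydroxy-3,4-dimethoxyphenyl)-7,8-dimethoxy-3,4-dihydro-2H-chromen-6-ol | COc1c(O)cc([C@H]2COc3c(cc(O)c(OC)c3OC)C2)c(O)c1OC
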